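The route rests on cutting the C8–C9 single bond at the centre of the (7E,9E)-diene of the acyl chain; both flanking alkenes are 1,2-disubstituted and E, so each half maps onto a terminal alkyne. In one flask, non-8-yn-2-one is syn-hydrosilylated and the resulting (E)-alkenyl disiloxane is cross-coupled with (E)-1-iododec-1-ene, which sets the C7=C8 geometry and forges C8–C9 together. The dienyl methyl ketone then supplies ring carbon C2: its enolate is acylated by the acid chloride of (R)-5-oxotetrahydrofuran-2-carboxylic acid, and a Dieckmann-type closure onto the lactone carbonyl frees the C6 hydroxyl and completes the 2-acylcyclohexane-1,3-dione ring.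

Key step: step 3

Remark: 14 is drawn as one enol form of a 2-acylcyclohexane-1,3-dione; the enol forms interconvert freely, so the route aims at the triketone with (R)-configuration at the carbinol carbon. Chain locants count from the exocyclic carbonyl carbon; ring locants are those of the name of 14.

**Route**

Step 1
Reactants: 1 1-decyne
Product: 3 (E)-1-iododec-1-ene, via (E)-dec-1-enylzirconocene chloride 2 (not isolated)
Conditions: Cp2Zr(H)Cl (1.2 equiv), THF, rt; then I2, 0 °C
Reagents that add atoms: iodine, II
Why: Hydrozirconation adds Zr–H syn across the terminal alkyne with zirconium at the terminal carbon, and iodinolysis of the C–Zr bond proceeds with retention, so the (E)-iodide should result (hydrozirconation–iodination).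

Step 2
Reactants: 4 oct-7-ynoic acid
Product: 6 non-8-yn-2-one, via trilithium gem-diolate acetylide 5 (not isolated)
Conditions: MeLi (3.3 equiv), Et2O–THF, 0 °C to rt; inverse quench into cold 1 M HCl
Reagents that add atoms: methyllithium, [Li]C
Why: Methyllithium adds to the lithium carboxylate to give a geminal dilithium diolate that does not collapse before the acidic quench, so over-addition is avoided and the lithium acetylide formed alongside is simply reprotonated (ketone synthesis from a carboxylic acid and an organolithium).

Step 3
Reactants: 6 non-8-yn-2-one; 3 (E)-1-iododec-1-ene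
Product: 8 (8E,10E)-nonadeca-8,10-dien-2-one, via bis(alkenyl)tetramethyldisiloxane 7 (not isolated)
Conditions: (HMe2Si)2O (0.55 equiv), Pt(dvds)(PtBu3) (0.5 mol %; dvds = 1,3-divinyl-1,1,3,3-tetramethyldisiloxane), THF, rt; then Bu4NF (2 equiv), Pd(dba)2 (5 mol %), 3, THF, rt
Reagents that add atoms: none
Why: The zerovalent platinum complex adds each Si–H of the disiloxane across the terminal alkyne of 6 by a Chalk–Harrod cycle (Si–H oxidative addition, syn insertion of the alkyne into Pt–H, C–Si reductive elimination), the bulky phosphine steering silicon to the terminal carbon, so 7 carries the (E)-CH=CH–Si unit that becomes C7=C8. Fluoride then turns the Si–O–Si unit into a hypervalent silicate or silanolate that transmetalates to the alkenylpalladium iodide formed by oxidative addition of zerovalent palladium into the C–I bond of 3, and reductive elimination forges C8–C9; oxidative addition and transmetalation both proceed with retention, so the (E,E)-diene should be delivered. The closest known reaction type is the one-pot hydrosilylation/Hiyama–Denmark coupling of terminal alkynes with aryl and alkenyl iodides. No ring is closed and no stereocentre is created; the stereochemical issue is the two alkene geometries, one set by syn-hydrometalation and one carried in from 3. The step needs β- over α-regioselectivity in the hydrosilylation, secured by the ligand and the unhindered alkyl alkyne, and chemoselectivity for the alkyne over the methyl ketone, which Pt/Si–H leaves alone and which should tolerate hydrated fluoride at room temperature.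

Step 4
Reactants: 9 (R)-5-oxotetrahydrofuran-2-carboxylic acid
Product: 10 (R)-5-oxotetrahydrofuran-2-carbonyl chloride
Conditions: (COCl)2 (1.2 equiv), DMF (cat.), CH2Cl2, 0 °C to rt; evaporated and used crude
Reagents that add atoms: oxalyl chloride, ClC(=O)C(=O)Cl
Why: Vilsmeier-type activation converts the acid into the acid chloride without base, so the lactone and the adjacent stereocentre from the chiral pool should stay untouched (acid chloride formation).

Step 5
Reactants: 8 (8E,10E)-nonadeca-8,10-dien-2-one; 10 (R)-5-oxotetrahydrofuran-2-carbonyl chloride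
Product: 12 (5R)-5-[(9E,11E)-3-oxoicosa-9,11-dienoyl]oxolan-2-one, via lithium enolate 11 (not isolated)
Conditions: 8 (2.0 equiv), LiN(iPr)2 (2.05 equiv), THF, −78 °C; then 10 (1.0 equiv), −78 °C; 1 M HCl quench; excess 8 recovered
Reagents that add atoms: none
Why: Kinetic deprotonation at the methyl group gives the terminal enolate 11, which is C-acylated by the acid chloride far faster than by the lactone carbonyl, the second equivalent of enolate taking up the acidic proton of the β-diketone so that no free amide base meets the acid chloride and the stereocentre is not touched (crossed Claisen-type C-acylation of a ketone enolate).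

Step 6
Reactants: 12 (5R)-5-[(9E,11E)-3-oxoicosa-9,11-dienoyl]oxolan-2-one
Product: 14 (6R)-3,6-dihydroxy-2-[(7E,9E)-octadeca-7,9-dienoyl]cyclohex-2-en-1-one, via hydroxy diketo methyl ester 13 (not isolated)
Conditions: NaOMe (2.5 equiv), degassed MeOH, argon, 0 °C to rt; then 1 M HCl to pH 2
Reagents that add atoms: none
Why: Methoxide deprotonates the β-diketone and reversibly opens the lactone to methyl ester 13, whose central diketonate carbon attacks the ester in a 6-exo-trig Dieckmann (Claisen-type) closure driven by formation of the strongly stabilised triketonate, while the carbinol stereocentre takes no part and is shielded from enolisation by the adjacent delocalised anion.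

**Compound list**

1 | 1-decyne | CCCCCCCCC#C | starting material
2 | (E)-dec-1-enylzirconocene chloride | CCCCCCCC/C=C/[Zr](Cl)(C1C=CC=C1)C1C=CC=C1 | intermediate
3 | (E)-1-iododec-1-ene | CCCCCCCC/C=C/I | intermediate
4 | oct-7-ynoic acid | C#CCCCCCC(=O)O | starting material
5 | trilithium gem-diolate acetylide from oct-7-ynoic acid and methyllithium | [Li]C#CCCCCCC(C)(O[Li])O[Li] | intermediate
6 | non-8-yn-2-one | C#CCCCCCC(C)=O | intermediate
7 | 1,3-bis[(1E)-8-oxonon-1-enyl]-1,1,3,3-tetramethyldisiloxane | CC(=O)CCCCC/C=C/[Si](C)(C)O[Si](C)(C)/C=C/CCCCCC(C)=O | intermediate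
8 | (8E,10E)-nonadeca-8,10-dien-2-one | CCCCCCCC/C=C/C=C/CCCCCC(C)=O | intermediate
9 | (R)-5-oxotetrahydrofuran-2-carboxylic acid | O=C(O)[C@H]1CCC(=O)O1 | starting material
10 | (R)-5-oxotetrahydrofuran-2-carbonyl chloride | O=C(Cl)[C@H]1CCC(=O)O1 | intermediate
11 | lithium (8E,10E)-nonadeca-1,8,10-trien-2-olate | CCCCCCCC/C=C/C=C/CCCCCC(=C)O[Li] | intermediate
12 | (5R)-5-[(9E,11E)-3-oxoicosa-9,11-dienoyl]oxolan-2-one | CCCCCCCC/C=C/C=C/CCCCCC(=O)CC(=O)[C@H]1CCC(=O)O1 | intermediate
13 | methyl (4R,13E,15E)-4-hydroxy-5,7-dioxotetracosa-13,15-dienoate | CCCCCCCC/C=C/C=C/CCCCCC(=O)CC(=O)[C@H](O)CCC(=O)OC | intermediate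
14 | (6R)-3,6-dihydroxy-2-[(7E,9E)-octadeca-7,9-dienoyl]cyclohex-2-en-1-one | CCCCCCCC/C=C/C=C/CCCCCC(=O)C1=C(O)CC[C@@H](O)C1=O | target

**Step count**

Total step count: 6. Longest linear sequence: 4 (steps 2, 3, 5, 6, from oct-7-ynoic acid).

**Steps most likely to fail**

Step 6 (ring closure). The diketonate may add too slowly to the ester. Retro-Claisen cleavage by methoxide, enediol-mediated loss of configuration at the carbinol carbon, or cyclodehydration of opened material to a 3(2H)-furanone on acidification could then compete. The fallback sets out from 12 and comes back at 14, with the hydroxyl masked and the ring closed by acid activation instead of ester condensation. The lactone is saponified (LiOH, THF–H2O, 0 °C) to lithium (4R,13E,15E)-4-hydroxy-5,7-dioxotetracosa-13,15-dienoate F1. This salt is silylated without acidification (TBSCl, imidazole, DMF) to tert-butyldimethylsilyl (4R,13E,15E)-4-[(tert-butyldimethylsilyl)oxy]-5,7-dioxotetracosa-13,15-dienoate F2. Mild cleavage of the silyl ester (K2CO3, MeOH–H2O) gives (4R,13E,15E)-4-[(tert-butyldimethylsilyl)oxy]-5,7-dioxotetracosa-13,15-dienoic acid F3. Carbodiimide activation (EDC·HCl, DMAP, CH2Cl2) should then effect intramolecular C-acylation of the 1,3-diketone, directly or by way of the enol lactone and its DMAP-mediated O-to-C acyl shift, to give (6R)-6-[(tert-butyldimethylsilyl)oxy]-3-hydroxy-2-[(7E,9E)-octadeca-7,9-dienoyl]cyclohex-2-en-1-one F4. HF·pyridine in THF releases 14.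

Step 5 (acylation). O-acylation or double acylation of the enolate, proton transfer that stops the reaction at partial conversion, or ketene formation from the α-acyloxy acid chloride with erosion of configuration at the lactone stereocentre may intervene. The fallback sets out from 9 and 8 and comes back at 12, replacing the Claisen-type acylation by aldol addition and oxidation. Acid 9 is reduced chemoselectively (BH3·SMe2, THF) to (R)-5-(hydroxymethyl)oxolan-2-one F5 and oxidised (Dess–Martin periodinane, CH2Cl2) to (R)-5-oxooxolane-2-carbaldehyde F6, which is used at once. Addition of one equivalent of lithium enolate 11 at −78 °C gives (5R)-5-[(9E,11E)-1-hydroxy-3-oxoicosa-9,11-dienyl]oxolan-2-one F7 as a mixture of carbinol epimers. Dess–Martin oxidation converges both epimers to 12.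

Step 3 (key step). Incomplete β-regioselectivity in the hydrosilylation, or slow fluoride-promoted transmetalation that allows protodesilylation and homocoupling of 3, may lower the efficiency or the isomeric purity of the diene. The fallback sets out from 6 and 3 and comes back at 8, using an isolated and purified boron partner instead of the silicon species made in the flask. Copper-catalysed formal hydroboration of 6 (B2pin2, CuCl, Xantphos, NaOtBu, MeOH, THF, rt) gives (E)-9-(4,4,5,5-tetramethyl-1,3,2-dioxaborolan-2-yl)non-8-en-2-one F8. Suzuki–Miyaura coupling with 3 (Pd(dppf)Cl2, aq. K3PO4, THF, 50 °C) forms the same C8–C9 bond with retention at both alkenes.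

**Further compounds**

F1 | step 6 | lithium (4R,13E,15E)-4-hydroxy-5,7-dioxotetracosa-13,15-dienoate | CCCCCCCC/C=C/C=C/CCCCCC(=O)CC(=O)[C@H](O)CCC(=O)[O-].[Li+]
F2 | step 6 | tert-butyldimethylsilyl (4R,13E,15E)-4-[(tert-butyldimethylsilyl)oxy]-5,7-dioxotetracosa-13,15-dienoate | CCCCCCCC/C=C/C=C/CCCCCC(=O)CC(=O)[C@H](O[Si](C)(C)C(C)(C)C)CCC(=O)O[Si](C)(C)C(C)(C)C
F3 | step 6 | (4R,13E,15E)-4-[(tert-butyldimethylsilyl)oxy]-5,7-dioxotetracosa-13,15-dienoic acid | CCCCCCCC/C=C/C=C/CCCCCC(=O)CC(=O)[C@H](O[Si](C)(C)C(C)(C)C)CCC(=O)O
F4 | step 6 | (6R)-6-[(tert-butyldimethylsilyl)oxy]-3-hydroxy-2-[(7E,9E)-octadeca-7,9-dienoyl]cyclohex-2-en-1-one | CCCCCCCC/C=C/C=C/CCCCCC(=O)C1=C(O)CC[C@@H](O[Si](C)(C)C(C)(C)C)C1=O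
F5 | step 5 | (R)-5-(hydroxymethyl)oxolan-2-one | OC[C@H]1CCC(=O)O1
F6 | step 5 | (R)-5-oxooxolane-2-carbaldehyde | O=C[C@H]1CCC(=O)O1
F7 | step 5 | (5R)-5-[(9E,11E)-1-hydroxy-3-oxoicosa-9,11-dienyl]oxolan-2-one | CCCCCCCC/C=C/C=C/CCCCCC(=O)CC(O)[C@H]1CCC(=O)O1
F8 | step 3 | (E)-9-(4,4,5,5-tetramethyl-1,3,2-dioxaborolan-2-yl)non-8-en-2-one | CC(=O)CCCCC/C=C/B1OC(C)(C)C(C)(C)O1
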